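**Retrosynthetic overview**
1. Target 26 comes from its bis-MOM ether 25. Both pyranone rings of 25 are closed last and together, from bis(diazoketone) 22 and two equivalents of salicylaldehyde 9 (double Wolff 1,2-shift, ketene O-acylation, aldol condensation).
2. 22 comes from diacid 20, made by cross-metathesis of vinyl acid 18 with acrylic acid.
3. 18 comes from ring expansion of the cyclopropane-fused tricyclic lactone 16 (bicyclo[3.1.0]hexane to cyclohexene) with vinyl transfer to the methyl-bearing cyclopropane carbon. This one step makes the six-membered ring, the quaternary centre and the cis relationship.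
4. 16 comes from butenolide ketone 12 by intramolecular diazoalkane cyclopropanation. 12 comes from α-angelica lactone and methyl vinyl ketone by an asymmetric vinylogous Michael addition, the only external source of chirality.
5. 9 comes from resorcinol by two directed ortho-lithiations. Ring order: cyclopentane and cyclopropane (step 5), then cyclohexene (step 6), then the two pyranones (step 9).

Assumption: the target SMILES is read as the (1R,2R)-cyclohexene with the ring-bound coumarin and the alkenyl chain cis; which catalyst pseudoenantiomer gives (R)-12 in step 4 is not assigned in advance.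

Step 1
Reactants: 1 resorcinol
Product: 2 1,3-bis(methoxymethoxy)benzene
Conditions: NaH (2.3 equiv), MOMCl (2.3 equiv), DMF, 0 °C → rt
Reagents that add atoms: chloromethyl methyl ether (MOMCl), COCCl
Why: Williamson-type O-alkylation of both phenoxides; the MOM acetals protect the phenols and act as directing groups for both later lithiations.

Step 2
Reactants: 2 1,3-bis(methoxymethoxy)benzene
Product: 6 2-methoxy-1,3-bis(methoxymethoxy)benzene, via aryllithium 3 (not isolated), via arylboronate 4 (not isolated), via phenol 5 (not isolated)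
Conditions: n-BuLi, THF, 0 °C; B(OMe)3, −78 °C → rt; H2O2, aq NaOH, 0 °C; then Me2SO4, rt
Reagents that add atoms: hydrogen peroxide, OO; dimethyl sulfate, COS(=O)(=O)OC
Why: Cooperative directed ortho-metalation between the two OMOM groups gives only the C2 anion, and borylation–peroxide oxidation followed by Williamson methylation of the phenoxide in the same alkaline medium is standard and leaves the acetals untouched.

Step 3
Reactants: 6 2-methoxy-1,3-bis(methoxymethoxy)benzene
Product: 9 2-hydroxy-3-methoxy-4-(methoxymethoxy)benzaldehyde, via aryllithium 7 (not isolated), via bis-MOM aldehyde 8 (not isolated)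
Conditions: n-BuLi, TMEDA, THF, 0 °C; DMF, −78 °C → rt; then 1 M aq HCl, THF, rt (stopped at mono-cleavage)
Reagents that add atoms: N,N-dimethylformamide, CN(C)C=O
Why: Directed ortho-metalation next to OMOM (the two ortho C–H positions are equivalent) and Bouveault-type formylation; in dilute acid the MOM group squeezed between CHO and OMe hydrolyses first because the freed phenol is hydrogen-bonded to the aldehyde.

Step 4
Reactants: 10 α-angelica lactone; 11 methyl vinyl ketone
Product: 12 (R)-5-methyl-5-(3-oxobutyl)furan-2(5H)-one
Conditions: quinine- or quinidine-derived 3,5-(CF3)2C6H3-squaramide (10 mol %, pseudoenantiomer giving the R butenolide), 11 (1.5 equiv), toluene, −20 °C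
Reagents that add atoms: none
Why: Direct asymmetric vinylogous Michael addition, in which the quinuclidine deprotonates 10 to its 2-oxyfuran dienolate, the squaramide binds the enone, and attack through the γ-carbon gives the conjugated butenolide and sets the quaternary C5 stereocentre (R).

Step 5
Reactants: 12 (R)-5-methyl-5-(3-oxobutyl)furan-2(5H)-one
Product: 16 γ-lactone of (1S,2R,5S,6R)-2-hydroxy-2,5-dimethylbicyclo[3.1.0]hexane-6-carboxylic acid (tricyclic; carboxyl carbon endo on C6), via tosylhydrazone 13 (not isolated), via diazoalkane 14 (not isolated), via pyrazoline 15 (not isolated)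
Conditions: TsNHNH2, MeOH, rt, evaporate; LiN(SiMe3)2 (1.0 equiv), THF, −78 °C → rt; toluene, 90 °C; then hν (350 nm), rt
Reagents that add atoms: none
Why: Bamford–Stevens generation of the diazoalkane, intramolecular 1,3-dipolar cycloaddition to the electron-poor butenolide (diazo carbon to the β-carbon, three-atom tether) and photochemical nitrogen extrusion from the 1-pyrazoline; the tether allows addition only on the butenolide face carrying the side chain, so C1, C5 and C6 of 16 follow from the stereocentre of 12 and the carboxyl carbon is necessarily endo.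

Step 6
Reactants: 16 tricyclic lactone
Product: 18 (1R,6R)-6-ethenyl-3,6-dimethylcyclohex-2-ene-1-carboxylic acid (vinyl and CO2H cis), via zwitterion 17 (not isolated)
Conditions: (CH2=CH)3Al (2 equiv, from AlCl3 + 3 CH2=CHMgBr, THF stripped), CH2Cl2–toluene, −60 → 0 °C; 1 M aq HCl
Reagents that add atoms: vinylmagnesium bromide, C=C[Mg]Br (used as trivinylaluminium, C=C[Al](C=C)C=C)
Why: Proposed new method: the Lewis-acidic alane binds the lactone carbonyl and ionises the strained tertiary cyclopropylcarbinyl C2–O bond; in zwitterion 17 the charge is shared with the methyl-bearing cyclopropane carbon C5 (C6 carries the carboxylate and cannot take charge), so the internal C1–C5 bond breaks (five- to six-membered ring, new C1=C2 alkene) while the carboxylate-bound trivinylaluminate hands one vinyl group to C5 through a six-membered transition state from the side opposite the breaking bond, that is with inversion and on the face of the endo carboxylate, which makes vinyl and CO2H cis and gives (1R,6R)-18 from (1S,2R,5S,6R)-16; the closest known reaction types are the acid-induced thujane to p-menthene ring expansion (sabinene hydrate to terpinen-4-ol), stereoinvertive substitution at quaternary cyclopropylcarbinyl carbons in acyclic series and the coupling of tertiary alkyl halides with organoalanes, and what is new is the lactone leaving group that relays the nucleophile, the tertiary carbinyl terminus and the ring-expanding bicyclic setting.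

Step 7
Reactants: 18 vinyl acid; 19 acrylic acid
Product: 20 (2E)-3-[(1R,2R)-2-carboxy-1,4-dimethylcyclohex-3-en-1-yl]prop-2-enoic acid
Conditions: 19 (5 equiv), second-generation Hoveyda–Grubbs catalyst RuCl2(H2IMes)(=CH-C6H4-2-OiPr) (5 mol %), CH2Cl2, 40 °C
Reagents that add atoms: none
Why: Olefin cross-metathesis, in which a vinyl group on a quaternary carbon does not homodimerise, acrylic acid is the matching electron-poor partner, the E-enoic acid forms for steric reasons and the trisubstituted ring alkene is inert.

Step 8
Reactants: 20 diacid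
Product: 22 (3E)-1-diazo-4-[(1R,2R)-2-(diazoacetyl)-1,4-dimethylcyclohex-3-en-1-yl]but-3-en-2-one, via bis(acid chloride) 21 (not isolated)
Conditions: (COCl)2, DMF (cat.), CH2Cl2, 0 °C → rt, evaporate; TMSCHN2 (5 equiv), MeCN–THF, 0 °C
Reagents that add atoms: (trimethylsilyl)diazomethane, C[Si](C)(C)C=[N+]=[N-]
Why: Acid chloride formation and C-acylation of the silyl diazomethane (first stage of the Arndt–Eistert sequence); no amine base is present, so the allylic α-stereocentre is not enolised, and the bulky β-substituent and bulky diazo reagent suppress pyrazoline formation at the enoyl unit.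

Step 9
Reactants: 22 bis(diazoketone); 9 2-hydroxy-3-methoxy-4-(methoxymethoxy)benzaldehyde (2.2 equiv)
Product: 25 bis-MOM ether of the target, via bis-ketene 23 (not isolated), via bis(aryl ester) 24 (not isolated)
Conditions: toluene, hν (450 nm LED), rt; then DBU (2.5 equiv), 4 Å MS, 70 °C
Reagents that add atoms: none
Why: Double photochemical Wolff rearrangement (1,2-shift of the ring carbon with retention and of the E-alkenyl carbon), capture of both ketenes by the phenol of 9, then DBU-induced intramolecular aldol (Knoevenagel-type) condensation of each 2-formylaryl ester closes the two pyranone rings; light is used before any coumarin exists and no stereocentre is α to a carbonyl after the shift.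

Step 10
Reactants: 25 bis-MOM ether
Product: 26 target, 7-hydroxy-3-{(E)-2-[(1R,2R)-2-(7-hydroxy-8-methoxy-2-oxo-2H-chromen-3-yl)-1,4-dimethylcyclohex-3-en-1-yl]ethenyl}-8-methoxy-2H-chromen-2-one
Conditions: HCl (0.5 M in MeOH), THF, 40 °C
Reagents that add atoms: none
Why: Acid-catalysed acetal exchange removes both aryl MOM ethers under conditions that leave the lactones, the alkenyl chain and the trisubstituted alkene untouched.

**Compound list**
1 | resorcinol | Oc1cccc(O)c1 | starting material
2 | 1,3-bis(methoxymethoxy)benzene | COCOc1cccc(OCOC)c1 | intermediate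
3 | 2,6-bis(methoxymethoxy)phenyllithium | [Li]c1c(OCOC)cccc1OCOC | intermediate
4 | dimethyl 2,6-bis(methoxymethoxy)phenylboronate | COB(OC)c1c(OCOC)cccc1OCOC | intermediate
5 | 2,6-bis(methoxymethoxy)phenol | Oc1c(OCOC)cccc1OCOC | intermediate
6 | 2-methoxy-1,3-bis(methoxymethoxy)benzene | COCOc1cccc(OCOC)c1OC | intermediate
7 | 3-methoxy-2,4-bis(methoxymethoxy)phenyllithium | [Li]c1ccc(OCOC)c(OC)c1OCOC | intermediate
8 | 3-methoxy-2,4-bis(methoxymethoxy)benzaldehyde | O=Cc1ccc(OCOC)c(OC)c1OCOC | intermediate
9 | 2-hydroxy-3-methoxy-4-(methoxymethoxy)benzaldehyde | O=Cc1ccc(OCOC)c(OC)c1O | intermediate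
10 | α-angelica lactone (5-methylfuran-2(3H)-one) | CC1=CCC(=O)O1 | starting material
11 | methyl vinyl ketone | CC(=O)C=C | starting material
12 | (R)-5-methyl-5-(3-oxobutyl)furan-2(5H)-one | CC(=O)CC[C@]1(C)C=CC(=O)O1 | intermediate
13 | N-tosylhydrazone of 12 | Cc1ccc(cc1)S(=O)(=O)NN=C(C)CC[C@]1(C)C=CC(=O)O1 | intermediate
14 | (R)-5-(3-diazobutyl)-5-methylfuran-2(5H)-one | CC(=[N+]=[N-])CC[C@]1(C)C=CC(=O)O1 | intermediate
15 | tricyclic 1-pyrazoline (diazo carbon on butenolide C4, terminal N on C3, all ring fusions cis) | O=C1O[C@]2(C)CC[C@]3(C)N=N[C@H]1[C@H]23 | intermediate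
16 | γ-lactone of (1S,2R,5S,6R)-2-hydroxy-2,5-dimethylbicyclo[3.1.0]hexane-6-carboxylic acid | O=C1O[C@]2(C)CC[C@]3(C)[C@H]1[C@H]23 | intermediate
17 | zwitterion: 2,5-dimethylbicyclo[3.1.0]hex-2-yl cation carrying the 6-endo carboxylato(trivinyl)aluminate | C[C+]1CC[C@@]2(C)[C@@H]1[C@H]2C(=O)O[Al-](C=C)(C=C)C=C | intermediate
18 | (1R,6R)-6-ethenyl-3,6-dimethylcyclohex-2-ene-1-carboxylic acid | C=C[C@@]1(C)CCC(C)=C[C@H]1C(=O)O | intermediate
19 | acrylic acid | OC(=O)C=C | starting material
20 | (2E)-3-[(1R,2R)-2-carboxy-1,4-dimethylcyclohex-3-en-1-yl]prop-2-enoic acid | OC(=O)/C=C/[C@@]1(C)CCC(C)=C[C@H]1C(=O)O | intermediate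
21 | bis(acid chloride) of 20 | ClC(=O)/C=C/[C@@]1(C)CCC(C)=C[C@H]1C(Cl)=O | intermediate
22 | (3E)-1-diazo-4-[(1R,2R)-2-(diazoacetyl)-1,4-dimethylcyclohex-3-en-1-yl]but-3-en-2-one | [N-]=[N+]=CC(=O)/C=C/[C@@]1(C)CCC(C)=C[C@H]1C(=O)C=[N+]=[N-] | intermediate
23 | bis-ketene from 22 | O=C=C/C=C/[C@@]1(C)CCC(C)=C[C@H]1C=C=O | intermediate
24 | bis(2-formyl-6-methoxy-5-(methoxymethoxy)phenyl) ester of the doubly homologated diacid | O=Cc1ccc(OCOC)c(OC)c1OC(=O)C/C=C/[C@@]1(C)CCC(C)=C[C@H]1CC(=O)Oc1c(C=O)ccc(OCOC)c1OC | intermediate
25 | 7,7'-bis-O-MOM ether of the target, (1R,2R), E | COc1c(OCOC)ccc2cc(/C=C/[C@@]3(C)CCC(C)=C[C@H]3c3cc4ccc(OCOC)c(OC)c4oc3=O)c(=O)oc12 | intermediate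
26 | CNP0264408.1 | COc1c(O)ccc2cc(/C=C/[C@@]3(C)CCC(C)=C[C@H]3c3cc4ccc(O)c(OC)c4oc3=O)c(=O)oc12 | target

**Step count**
Total steps: 10. Longest linear sequence: 7 (steps 4–10). The arene branch (steps 1–3) joins at step 9.

**Steps most likely to fail**

1. Step 6 (the new reaction).
   - Risks: vinyl capture at the carbinyl carbon C2 without ring expansion, proton loss from the cation to cyclohexadiene acids, and slow ionisation if the alane stays THF-solvated.
   - Fallback (known chemistry): it sets out from 16 and comes back at 20. Ionise 16 with TiCl4 in CH2Cl2 at −78 °C in the presence of allyltrimethylsilane. This is a Hosomi–Sakurai capture of a tertiary carbocation by an external π-nucleophile, which attacks anti to the breaking cyclopropane bond and gives (1R,6R)-3,6-dimethyl-6-(prop-2-en-1-yl)cyclohex-2-ene-1-carboxylic acid F1. Isomerise the allyl group with RuHCl(CO)(PPh3)3 in toluene at 80 °C to (1R,6R)-3,6-dimethyl-6-[(E)-prop-1-en-1-yl]cyclohex-2-ene-1-carboxylic acid F2. Cross-metathesis of F2 with 19 under the conditions of step 7 then gives 20.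

2. Step 5.
   - Risks: 1,2-hydrogen shift of the dialkyl diazo compound or carbene to alkenes, and tautomerisation of 15 to the 2-pyrazoline, which no longer loses nitrogen.
   - Fallback: it sets out from 12 and comes back at 16. It replaces the diazo route by a polar Michael-initiated ring closure of a sulfonium ylide (Corey–Chaykovsky type). Reduce the ketone with NaBH4 in MeOH at −20 °C to (5R)-5-(3-hydroxybutyl)-5-methylfuran-2(5H)-one F3 (carbinol epimers, of no consequence). Convert it with I2, PPh3 and imidazole into (5R)-5-(3-iodobutyl)-5-methylfuran-2(5H)-one F4. Alkylate diphenyl sulfide with F4 and AgBF4 to give {4-[(2R)-2-methyl-5-oxo-2,5-dihydrofuran-2-yl]butan-2-yl}diphenylsulfonium tetrafluoroborate F5. Treat F5 with LiN(iPr)2 in DME at −78 °C. The ylide carbon adds to the butenolide β-carbon on the tether face, and the lactone enolate displaces diphenyl sulfide to close the cyclopropane of 16.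

3. Step 9.
   - Risks: side reactions of the vinylketene, and a slow aldol closure at the hindered ester next to the ring.
   - Fallback: it sets out from 22 and comes back at 26. It replaces the intramolecular cascade by intermolecular ester-enolate aldol chemistry. Run the Wolff rearrangement of 22 in methanol (hν 450 nm) to give methyl (3E)-4-[(1R,2R)-2-(2-methoxy-2-oxoethyl)-1,4-dimethylcyclohex-3-en-1-yl]but-3-enoate F6. Deprotonate both ester α-positions with LiN(iPr)2 (2.5 equiv, THF, −78 °C) and add aldehyde 8, isolated from step 3 by a neutral work-up, to give the bis(β-hydroxy ester) double aldol adduct F7 (mixture at the new centres, which are destroyed later). Warm F7 in HCl/MeOH at 55 °C to cleave all four MOM groups, lactonise each ortho-phenol onto its methyl ester and dehydrate. This gives 26 directly.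

**Further compounds**
F1 | step 6 | (1R,6R)-3,6-dimethyl-6-(prop-2-en-1-yl)cyclohex-2-ene-1-carboxylic acid | C=CC[C@@]1(C)CCC(C)=C[C@H]1C(=O)O
F2 | step 6 | (1R,6R)-3,6-dimethyl-6-[(E)-prop-1-en-1-yl]cyclohex-2-ene-1-carboxylic acid | C/C=C/[C@@]1(C)CCC(C)=C[C@H]1C(=O)O
F3 | step 5 | (5R)-5-(3-hydroxybutyl)-5-methylfuran-2(5H)-one | CC(O)CC[C@]1(C)C=CC(=O)O1
F4 | step 5 | (5R)-5-(3-iodobutyl)-5-methylfuran-2(5H)-one | CC(I)CC[C@]1(C)C=CC(=O)O1
F5 | step 5 | {4-[(2R)-2-methyl-5-oxo-2,5-dihydrofuran-2-yl]butan-2-yl}diphenylsulfonium tetrafluoroborate | CC(CC[C@]1(C)C=CC(=O)O1)[S+](c1ccccc1)c1ccccc1.F[B-](F)(F)F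
F6 | step 9 | methyl (3E)-4-[(1R,2R)-2-(2-methoxy-2-oxoethyl)-1,4-dimethylcyclohex-3-en-1-yl]but-3-enoate | COC(=O)C/C=C/[C@@]1(C)CCC(C)=C[C@H]1CC(=O)OC
F7 | step 9 | bis(β-hydroxy ester) double aldol adduct of F6 with 8 | COC(=O)C(C(O)c1ccc(OCOC)c(OC)c1OCOC)/C=C/[C@@]1(C)CCC(C)=C[C@H]1C(C(=O)OC)C(O)c1ccc(OCOC)c(OC)c1OCOC
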